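**Plan**
- Retrosynthesis: the five benzyl ethers come off last. The dihydropyran is then cut across O1–C2 and C3–C4 in one retro-[4+2], giving an o-quinone methide on the isovalerylphloroglucinol ring and an (E)-β-isopropylstyrene on the diformylphloroglucinol ring. The styrene is cut at the aryl–vinyl bond, the diene precursor at aryl–CH2OH and aryl–acyl.
- Enabling feature: C4 is an unsubstituted methylene ortho to the ring oxygen O1 on an electron-rich arene (C8a/C4a). This is a latent 1-oxadiene O1=C8a–C4a=C4H2, reached by transient dearomatisation. C2 and C3 carry aryl and isopropyl trans, a latent (E)-alkene.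
- Forward: both benzene rings come from phloroglucinol (acylation on one; diformylation, bromination and Suzuki alkenylation on the other). The pyran is the only ring made and is closed last, in the step that joins the two halves.
- Regiocontrol: on the diene half only the hydroxyl para to the ketone is left free (the two flanking hydroxyls are benzyl ethers), so that oxygen alone can become O1.
- Stereochemistry: the trans C2/C3 relation comes from the (E)-alkene geometry (suprafacial cycloaddition); the absolute configuration (2R,3S) comes from a confined chiral Brønsted acid in the cycloaddition.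

Key step: step 10

Assumption: the (E)-alkenyl pinacol boronate of step 9 is a catalogue compound; the sense of induction of the chiral acid in step 10 has to be assigned on the first run, and the catalyst enantiomer that furnishes (2R,3S)-16 is the one taken.

**Route**

Step 1
Reactants: 1 phloroglucinol; 2 3-methylbutanoyl chloride
Product: 3 3-methyl-1-(2,4,6-trihydroxyphenyl)butan-1-one
Conditions: AlCl3 (3.5 equiv), CH2Cl2/MeNO2, 0 °C → 40 °C; then ice/aq. HCl
Reagents that add atoms: none
Why: Friedel–Crafts C-acylation of the highly activated triol; the first acyl group deactivates the ring, so monoacylation should dominate.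

Step 2
Reactants: 3 3-methyl-1-(2,4,6-trihydroxyphenyl)butan-1-one
Product: 4 1-[2,6-dihydroxy-4-(methoxymethoxy)phenyl]-3-methylbutan-1-one
Conditions: MOMCl (1.05 equiv), iPr2NEt, CH2Cl2, 0 °C
Reagents that add atoms: chloromethyl methyl ether, COCCl
Why: Williamson-type acetal ether formation is expected at the 4-OH, the most acidic hydroxyl and the only one not hydrogen-bonded to the ketone, when one equivalent of the chloride is used.

Step 3
Reactants: 4 1-[2,6-dihydroxy-4-(methoxymethoxy)phenyl]-3-methylbutan-1-one
Product: 5 1-[2,6-bis(benzyloxy)-4-(methoxymethoxy)phenyl]-3-methylbutan-1-one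
Conditions: BnBr (2.5 equiv), K2CO3, cat. Bu4NI, DMF, 60 °C
Reagents that add atoms: benzyl bromide, BrCc1ccccc1
Why: Williamson etherification under forcing conditions benzylates the two chelated ortho-hydroxyls in a polar aprotic medium that favours O- over C-alkylation, and the MOM ether is stable to base.

Step 4
Reactants: 5 1-[2,6-bis(benzyloxy)-4-(methoxymethoxy)phenyl]-3-methylbutan-1-one
Product: 6 1-[2,6-bis(benzyloxy)-4-hydroxyphenyl]-3-methylbutan-1-one
Conditions: HCl (cat.), MeOH/THF, 50 °C
Reagents that add atoms: none
Why: acid-catalysed acetal exchange (MOM cleavage) should free the 4-OH while the benzyl ethers and the hindered ketone stay untouched.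

Step 5
Reactants: 6 1-[2,6-bis(benzyloxy)-4-hydroxyphenyl]-3-methylbutan-1-one
Product: 8 1-[2,6-bis(benzyloxy)-4-hydroxy-3-(hydroxymethyl)phenyl]-3-methylbutan-1-one, via benzodioxaborin 7 (not isolated)
Conditions: PhB(OH)2, (CH2O)n, cat. EtCO2H, toluene, reflux (Dean–Stark); then propane-1,3-diol, THF, rt
Reagents that add atoms: formaldehyde (from paraformaldehyde), C=O; phenylboronic acid, OB(O)c1ccccc1 (its atoms are held only in 7)
Why: Nagata-type boronic-acid-templated ortho-hydroxymethylation delivers formaldehyde only ortho to the free phenol and holds the product as the dioxaborin, which blocks a second hydroxymethylation and diarylmethane formation, and neutral transesterification then releases the acid-sensitive salicyl alcohol.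

Step 6
Reactants: 1 phloroglucinol
Product: 10 2,4,6-trihydroxybenzene-1,3-dicarbaldehyde, via bis-iminium salt 9 (not isolated)
Conditions: POCl3 (2.2 equiv), DMF, 1,4-dioxane, 0 °C → rt; then H2O
Reagents that add atoms: N,N-dimethylformamide, CN(C)C=O (formyl carbon); water, O (formyl oxygen)
Why: Vilsmeier–Haack formylation with two equivalents of the chloroiminium reagent should formylate twice, the third position being deactivated by the two iminium groups, and aqueous work-up hydrolyses the bis-iminium salt.

Step 7
Reactants: 10 2,4,6-trihydroxybenzene-1,3-dicarbaldehyde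
Product: 11 5-bromo-2,4,6-trihydroxybenzene-1,3-dicarbaldehyde
Conditions: NBS (1.0 equiv), MeCN, 0 °C → rt
Reagents that add atoms: N-bromosuccinimide, O=C1CCC(=O)N1Br
Why: electrophilic aromatic bromination at the single remaining ring C–H, the nucleophilic carbon of the vinylogous acid.

Step 8
Reactants: 11 5-bromo-2,4,6-trihydroxybenzene-1,3-dicarbaldehyde
Product: 12 2,4,6-tris(benzyloxy)-5-bromobenzene-1,3-dicarbaldehyde
Conditions: BnBr (4 equiv), K2CO3, cat. Bu4NI, DMF, 60 °C
Reagents that add atoms: benzyl bromide, BrCc1ccccc1
Why: Williamson etherification; with the ring fully substituted only O-alkylation is open, and the carbonate/DMF medium should overcome the chelation of the hydroxyls to the formyl groups.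

Step 9
Reactants: 12 2,4,6-tris(benzyloxy)-5-bromobenzene-1,3-dicarbaldehyde; 13 4,4,5,5-tetramethyl-2-[(E)-3-methylbut-1-en-1-yl]-1,3,2-dioxaborolane
Product: 14 2,4,6-tris(benzyloxy)-5-[(E)-3-methylbut-1-en-1-yl]benzene-1,3-dicarbaldehyde
Conditions: Pd(OAc)2 (5 mol %), SPhos (10 mol %), K3PO4, toluene/H2O, 80 °C
Reagents that add atoms: none
Why: Suzuki–Miyaura coupling with a dialkylbiarylphosphine ligand suited to di-ortho-substituted aryl bromides; transmetalation and reductive elimination retain the (E)-geometry of the alkenyl boronate, and the aldehydes are tolerated.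

Step 10
Reactants: 8 1-[2,6-bis(benzyloxy)-4-hydroxy-3-(hydroxymethyl)phenyl]-3-methylbutan-1-one; 14 2,4,6-tris(benzyloxy)-5-[(E)-3-methylbut-1-en-1-yl]benzene-1,3-dicarbaldehyde
Product: 16 5-[(2R,3S)-5,7-bis(benzyloxy)-6-(3-methylbutanoyl)-3-(propan-2-yl)-3,4-dihydro-2H-1-benzopyran-2-yl]-2,4,6-tris(benzyloxy)benzene-1,3-dicarbaldehyde, via o-quinone methide 15 (not isolated)
Conditions: the appropriate enantiomer of IDPi (BINOL-derived imidodiphosphorimidate, N-triflyl core, bulky 3,3′-aryl groups; 5 mol %), 5 Å MS, CHCl3, −20 °C; 8 added over several hours to 14 (1.5 equiv)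
Reagents that add atoms: none
Why: Proposed new method: the chiral acid dehydrates 8 to o-quinone methide 15 (transient dearomatisation of the phenol ring) and keeps it hydrogen-bonded or ion-paired in its pocket, where C-β of styrene 14 attacks the exocyclic CH2 while the quinone oxygen bonds to the benzylic carbon, a concerted-asynchronous inverse-electron-demand oxa-[4+2] that rearomatises the ring. The closest known reaction types are the chiral phosphoric acid and imidodiphosphorimidate catalysed oxa-Diels–Alder reactions of o-quinone methides generated from o-hydroxybenzyl alcohols with vinylarenes and the racemic o-quinone methide/styrene cycloaddition of phloroglucinols; not yet shown is the pairing of an unsubstituted methide with a β-branched styrene that has no hydrogen-bond donor. The dihydropyran is closed by intermolecular [4+2] cycloaddition, which forms C4–C3 and O1–C2 together. The trans C2/C3 relation is set by the (E)-geometry of 14 through suprafacial addition (and is also the favoured diequatorial outcome should the closure be stepwise), and the absolute (2R,3S) sense by the catalyst, which must tell apart the two faces of the alkene inside its confined pocket. The step needs regiocontrol at oxygen, secured because only the hydroxyl para to the ketone is free, orientation, secured by the polarisation of 15 (electrophilic CH2) and 14 (nucleophilic C-β, cation-stabilising aryl), and chemoselectivity against alkylation of 8 by 15, secured by slow addition of 8 to an excess of 14.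

Step 11
Reactants: 16 5-[(2R,3S)-5,7-bis(benzyloxy)-6-(3-methylbutanoyl)-3-(propan-2-yl)-3,4-dihydro-2H-1-benzopyran-2-yl]-2,4,6-tris(benzyloxy)benzene-1,3-dicarbaldehyde
Product: 17 5-[(2R,3S)-5,7-dihydroxy-6-(3-methylbutanoyl)-3-(propan-2-yl)-3,4-dihydro-2H-1-benzopyran-2-yl]-2,4,6-trihydroxybenzene-1,3-dicarbaldehyde (CNP0551232.1)
Conditions: BCl3 (excess), pentamethylbenzene, CH2Cl2, −78 °C; MeOH quench at −78 °C, aqueous work-up
Reagents that add atoms: none
Why: Lewis-acid debenzylation with a cation scavenger; all five benzyl ethers sit ortho to a carbonyl, so chelation should speed their cleavage at −78 °C, the benzyl cations are trapped by pentamethylbenzene, and the aldehydes, the ketone and the two stereocentres (neither next to a carbonyl) should be left untouched.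

**Compound list**
1 | phloroglucinol (benzene-1,3,5-triol) | Oc1cc(O)cc(O)c1 | starting material
2 | 3-methylbutanoyl chloride | CC(C)CC(=O)Cl | starting material
3 | 3-methyl-1-(2,4,6-trihydroxyphenyl)butan-1-one | CC(C)CC(=O)c1c(O)cc(O)cc1O | intermediate
4 | 1-[2,6-dihydroxy-4-(methoxymethoxy)phenyl]-3-methylbutan-1-one | CC(C)CC(=O)c1c(O)cc(OCOC)cc1O | intermediate
5 | 1-[2,6-bis(benzyloxy)-4-(methoxymethoxy)phenyl]-3-methylbutan-1-one | CC(C)CC(=O)c1c(OCc2ccccc2)cc(OCOC)cc1OCc1ccccc1 | intermediate
6 | 1-[2,6-bis(benzyloxy)-4-hydroxyphenyl]-3-methylbutan-1-one | CC(C)CC(=O)c1c(OCc2ccccc2)cc(O)cc1OCc1ccccc1 | intermediate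
7 | 1-[5,7-bis(benzyloxy)-2-phenyl-4H-1,3,2-benzodioxaborin-6-yl]-3-methylbutan-1-one | CC(C)CC(=O)c1c(OCc2ccccc2)cc2OB(c3ccccc3)OCc2c1OCc1ccccc1 | intermediate
8 | 1-[2,6-bis(benzyloxy)-4-hydroxy-3-(hydroxymethyl)phenyl]-3-methylbutan-1-one | CC(C)CC(=O)c1c(OCc2ccccc2)cc(O)c(CO)c1OCc1ccccc1 | intermediate
9 | bis-iminium dichloride: (2,4,6-trihydroxy-1,3-phenylene)bis(N,N-dimethylmethaniminium) dichloride | C[N+](C)=Cc1c(O)cc(O)c(C=[N+](C)C)c1O.[Cl-].[Cl-] | intermediate
10 | 2,4,6-trihydroxybenzene-1,3-dicarbaldehyde | O=Cc1c(O)cc(O)c(C=O)c1O | intermediate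
11 | 5-bromo-2,4,6-trihydroxybenzene-1,3-dicarbaldehyde | O=Cc1c(O)c(Br)c(O)c(C=O)c1O | intermediate
12 | 2,4,6-tris(benzyloxy)-5-bromobenzene-1,3-dicarbaldehyde | O=Cc1c(OCc2ccccc2)c(Br)c(OCc2ccccc2)c(C=O)c1OCc1ccccc1 | intermediate
13 | 4,4,5,5-tetramethyl-2-[(E)-3-methylbut-1-en-1-yl]-1,3,2-dioxaborolane | CC(C)/C=C/B1OC(C)(C)C(C)(C)O1 | starting material
14 | 2,4,6-tris(benzyloxy)-5-[(E)-3-methylbut-1-en-1-yl]benzene-1,3-dicarbaldehyde | CC(C)/C=C/c1c(OCc2ccccc2)c(C=O)c(OCc2ccccc2)c(C=O)c1OCc1ccccc1 | intermediate
15 | 3,5-bis(benzyloxy)-6-methylidene-4-(3-methylbutanoyl)cyclohexa-2,4-dien-1-one | CC(C)CC(=O)C1=C(OCc2ccccc2)C(=C)C(=O)C=C1OCc1ccccc1 | intermediate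
16 | 5-[(2R,3S)-5,7-bis(benzyloxy)-6-(3-methylbutanoyl)-3-(propan-2-yl)-3,4-dihydro-2H-1-benzopyran-2-yl]-2,4,6-tris(benzyloxy)benzene-1,3-dicarbaldehyde | CC(C)CC(=O)c1c(OCc2ccccc2)cc2c(c1OCc1ccccc1)C[C@@H](C(C)C)[C@H](c1c(OCc3ccccc3)c(C=O)c(OCc3ccccc3)c(C=O)c1OCc1ccccc1)O2 | intermediate
17 | 5-[(2R,3S)-5,7-dihydroxy-6-(3-methylbutanoyl)-3-(propan-2-yl)-3,4-dihydro-2H-1-benzopyran-2-yl]-2,4,6-trihydroxybenzene-1,3-dicarbaldehyde | CC(C)CC(=O)c1c(O)cc2c(c1O)C[C@@H](C(C)C)[C@H](c1c(O)c(C=O)c(O)c(C=O)c1O)O2 | target

**Summary**
Total step count: 11. Longest linear sequence: 7 steps (steps 1–5, 10, 11).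

**Steps most likely to fail**

1. Step 10 (proposed new method). The catalyst may not discriminate the faces of a hindered, β-branched styrene that offers it no hydrogen-bond contact. The o-quinone methide may also be consumed by Friedel–Crafts self-alkylation of unreacted phenol at its free ring position. Fallback, setting out from 8 and 14 and coming back at 16: the cycloaddition is run without chiral control. Intermediate 15 is generated with an achiral acid (diphenyl phosphate, CHCl3, 40 °C) or by heating in toluene, the known racemic o-quinone methide/styrene oxa-Diels–Alder. This should give the trans adduct as the racemate, that is 16 together with its mirror image, ent-16 F1. Preparative chromatography on a polysaccharide chiral stationary phase should then separate the two, and 16 re-enters the route at step 11.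

2. Step 11. Boron coordination may ionise the benzylic C2–O1 bond, opening the pyran ring, after which the cation is trapped by the scavenger or recloses with loss of the trans relation. Cleavage of the second benzyl ether beside the ketone may also stall. Fallback, setting out from 16 and coming back at 17: the Lewis-acid cleavage is replaced by neutral catalytic hydrogenolysis (H2, 1 atm, Pd(OH)2/C, EtOAc/THF, rt, stopped at full debenzylation). This is a reductive cleavage that does not pass through benzylic cations; it makes no new compound (F0).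

3. Step 5. The hydroxymethylated phenol may condense further to diarylmethanes if the boronate template forms slowly on this para-acyl phenol, or on release of the salicyl alcohol. Fallback, setting out from 6 and coming back at 8: magnesium-mediated ortho-formylation (MgCl2, Et3N, paraformaldehyde, MeCN, reflux) should give the salicylaldehyde 2,4-bis(benzyloxy)-6-hydroxy-3-(3-methylbutanoyl)benzaldehyde F2. NaBH4 (THF/MeOH, 0 °C) then reduces the aldehyde in preference to the twisted, di-ortho-substituted ketone and gives 8.

**Further compounds**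
F1 | step 10 | 5-[(2S,3R)-5,7-bis(benzyloxy)-6-(3-methylbutanoyl)-3-(propan-2-yl)-3,4-dihydro-2H-1-benzopyran-2-yl]-2,4,6-tris(benzyloxy)benzene-1,3-dicarbaldehyde (ent-16) | CC(C)CC(=O)c1c(OCc2ccccc2)cc2c(c1OCc1ccccc1)C[C@H](C(C)C)[C@@H](c1c(OCc3ccccc3)c(C=O)c(OCc3ccccc3)c(C=O)c1OCc1ccccc1)O2
F0 | step 11 | none | none
F2 | step 5 | 2,4-bis(benzyloxy)-6-hydroxy-3-(3-methylbutanoyl)benzaldehyde | CC(C)CC(=O)c1c(OCc2ccccc2)cc(O)c(C=O)c1OCc1ccccc1
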